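**Plan**

- Numbering: C1 (fusion CH next to the lactone C8=O), C2 (catechol CH), O3, C4H2, C5 (fusion CH), C6 (syringyl CH), O7, C8. The target is the all-cis (1R,2S,5S,6S) isomer, both aryl groups endo.
- Enabling feature: the tetrahydrofuran ring C1–C2–O3–C4–C5 has a 1,3-dicarbonyl-type carbon at C1 and an alkene-derived carbon (C6) on C5. O3–C4–C5(–C6) therefore maps onto an alkoxide/π-allyl dipole, and C2=C1(–C8) onto an arylidene Meldrum's acid.
- Retrosynthetic cuts, in order: three O–Si bonds; the extra carboxyl on C1; O7–C8 together with C6–H; C6=O back to C6=CH2; then O3–C2 and C1–C5 in one operation.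
- Forward: two arms (aldehyde to arylidene Meldrum's acid; arylboronate to racemic 2-(1-arylvinyl)oxirane) meet in the palladium step, which closes the tetrahydrofuran. The lactone ring closes second, when the C6 carbinol opens the Meldrum ring.
- Stereochemistry: C5 and C2 from the chiral palladium catalyst (stereoconvergent use of the racemic epoxide, 2,4-cis closure); C6 from a CBS reduction; C1 from the obligatory cis ring fusion on decarboxylation.

Key step: step 7

Assumption: the sense of induction of the chiral ligand on this 2-aryl-substituted allyl system cannot be predicted with certainty. Both ligand enantiomers are equally available; a first run shows which one delivers the step 7 adduct (11) as drawn.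

Remark: TIPS = triisopropylsilyl. It is chosen over TBS because the silyl ether para to the arylidene Meldrum's acid is activated towards nucleophiles. Compounds 5 and 7 are taken as commercial.

**Route**

Step 1
Reactants: 1 3,4-dihydroxybenzaldehyde
Product: 2 3,4-bis(triisopropylsilyloxy)benzaldehyde
Conditions: TIPSCl, imidazole, DMF, 40 °C
Reagents that add atoms: triisopropylsilyl chloride, CC(C)[Si](Cl)(C(C)C)C(C)C
Why: Imidazole-promoted silylation caps both phenols as bulky silyl ethers that should resist the nucleophiles met later and fall to fluoride at the end; no stereocentre is involved.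

Step 2
Reactants: 2 3,4-bis(triisopropylsilyloxy)benzaldehyde; 3 Meldrum's acid (2,2-dimethyl-1,3-dioxane-4,6-dione)
Product: 4 5-[3,4-bis(triisopropylsilyloxy)benzylidene]-2,2-dimethyl-1,3-dioxane-4,6-dione
Conditions: pyrrolidinium acetate (10 mol%), toluene, 4 Å MS, rt
Reagents that add atoms: none
Why: Knoevenagel condensation of the acidic Meldrum's acid with an aromatic aldehyde under mild amine/acid catalysis should give the arylidene derivative, a much stronger oxa-Michael acceptor than a dialkyl malonate and a latent source of the C8 carbonyl plus a traceless carboxyl.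

Step 3
Reactants: 5 2,6-dimethoxy-4-(4,4,5,5-tetramethyl-1,3,2-dioxaborolan-2-yl)phenol
Product: 6 [2,6-dimethoxy-4-(4,4,5,5-tetramethyl-1,3,2-dioxaborolan-2-yl)phenoxy]triisopropylsilane
Conditions: TIPSOTf, 2,6-lutidine, CH2Cl2, 0 °C to rt
Reagents that add atoms: triisopropylsilyl triflate, CC(C)[Si](OS(=O)(=O)C(F)(F)F)(C(C)C)C(C)C
Why: Silylation with the silyl triflate should overcome the hindrance of the di-ortho-methoxy phenol, and the pinacol boronate is inert to these conditions.

Step 4
Reactants: 6 the silylated arylboronate; 7 2-bromoprop-2-en-1-ol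
Product: 8 2-[3,5-dimethoxy-4-(triisopropylsilyloxy)phenyl]prop-2-en-1-ol
Conditions: Pd(dppf)Cl2 (3 mol%), aq. K3PO4, THF, 60 °C
Reagents that add atoms: none
Why: Suzuki–Miyaura coupling of an arylboronate with a 2-bromoallyl alcohol is a standard entry to 2-arylallyl alcohols; the hindered aryl silyl ether should survive aqueous phosphate and the free hydroxyl needs no protection.

Step 5
Reactants: 8 the 2-arylallyl alcohol
Product: 9 2-[3,5-dimethoxy-4-(triisopropylsilyloxy)phenyl]prop-2-enal
Conditions: activated MnO2, CH2Cl2, rt; filtered and used at once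
Reagents that add atoms: none
Why: Manganese dioxide oxidises allylic alcohols selectively under neutral heterogeneous conditions, so the polymerisation-prone 2-arylacrolein is obtained by simple filtration.

Step 6
Reactants: 9 the 2-arylacrolein
Product: 10 rac-2-{1-[3,5-dimethoxy-4-(triisopropylsilyloxy)phenyl]vinyl}oxirane
Conditions: Me3S+ I−, KHMDS, THF, −20 °C; then 9, −78 to 0 °C
Reagents that add atoms: trimethylsulfonium iodide, C[S+](C)C.[I-]
Why: Corey–Chaykovsky epoxidation: the unstabilised sulfonium methylide adds 1,2 to the enal carbonyl and the betaine closes to the oxirane; the epoxide is racemic by design because step 7 is stereoconvergent.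

Step 7
Reactants: 4 the arylidene Meldrum's acid; 10 the racemic vinyl epoxide (slight excess)
Product: 11 (1R,4S)-1-[3,4-bis(triisopropylsilyloxy)phenyl]-4-{1-[3,5-dimethoxy-4-(triisopropylsilyloxy)phenyl]vinyl}-8,8-dimethyl-2,7,9-trioxaspiro[4.5]decane-6,10-dione (aryl and arylvinyl cis on the tetrahydrofuran)
Conditions: Pd2(dba)3·CHCl3 (2.5 mol%), trans-N,N'-bis(2-diphenylphosphino-1-naphthoyl)cyclohexane-1,2-diamine (7.5 mol%, its enantiomer chosen for the (1R,4S) product), toluene, rt
Reagents that add atoms: none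
Why: Pd(0) ionises the allylic C–O bond of 10 to a zwitterionic 2-aryl-π-allylpalladium alkoxide; the alkoxide adds reversibly to the β-carbon of 4 (O3–C2), and the resulting Meldrum-stabilised carbanion alkylates the substituted allyl terminus anti to palladium (C1–C5), releasing Pd(0). The closest known reaction type is the palladium-catalysed (3+2) cycloaddition of vinyl epoxides with doubly activated alkenes, including its asymmetric variants with chiral diphosphine ligands. The tetrahydrofuran closes in a 5-exo mode on the π-allyl unit, the remaining alkene staying exocyclic; attack at the distal CH2 terminus would need a seven-membered ring. C5 is set by the ligand, because both enantiomers of 10 give diastereomeric π-allyl complexes that interconvert by π–σ–π through the unsubstituted CH2 terminus faster than they cyclise, and the chiral pocket should let one of them close preferentially. C2 is set under Curtin–Hammett conditions, since the oxa-Michael step is reversible and the envelope transition state with the C2 aryl and the allyl unit both pseudo-equatorial leads to the 2,4-cis ring; C1 is not yet stereogenic in the symmetric spiro-dione. The step needs oxygen-first regiochemistry and fast capture of the dipole, which the high electrophilicity of 4 and the soft, non-basic character of its carbanion should secure, while the bulky silyl ethers keep the phenols inert to the transient alkoxide.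

Step 8
Reactants: 11 the spiro cycloadduct
Product: 13 (1R,4S)-1-[3,4-bis(triisopropylsilyloxy)phenyl]-4-[3,5-dimethoxy-4-(triisopropylsilyloxy)benzoyl]-8,8-dimethyl-2,7,9-trioxaspiro[4.5]decane-6,10-dione, via ozonide 12 (not isolated)
Conditions: O3, CH2Cl2, −78 °C (indicator dye end point); Me2S, −78 °C to rt
Reagents that add atoms: ozone, [O-][O+]=O
Why: Ozonolysis (Criegee mechanism) of the 1,1-disubstituted styrene-type alkene should be far faster than attack on the oxygenated arenes, and the neutral sulfide work-up spares the base-sensitive β-alkoxy ketone and its C5–H.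

Step 9
Reactants: 13 the aryl ketone
Product: 15 (1R,2R,5S,6S)-2-[3,4-bis(triisopropylsilyloxy)phenyl]-6-[3,5-dimethoxy-4-(triisopropylsilyloxy)phenyl]-8-oxo-3,7-dioxabicyclo[3.3.0]octane-1-carboxylic acid, via carbinol 14 (not isolated)
Conditions: 2-methyl-CBS-oxazaborolidine (20 mol%) of the enantiomeric series that gives 6S, catecholborane, toluene, −78 to −40 °C; MeOH quench; then CH2Cl2, 40 °C
Reagents that add atoms: none
Why: Corey–Bakshi–Shibata reduction with the chosen catalyst enantiomer, the aryl ring acting as the large group, should deliver hydride to the Re face of C6 (6S) under reagent control, against the Felkin–Anh bias expected for this α-branched ketone (6R); the free carbinol then opens the cis-disposed Meldrum carbonyl by 5-exo-trig acyl substitution with loss of acetone, the only mode that gives a cis-fused lactone.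

Step 10
Reactants: 15 the lactone acid
Product: 16 (1R,2S,5S,6S)-2-[3,4-bis(triisopropylsilyloxy)phenyl]-6-[3,5-dimethoxy-4-(triisopropylsilyloxy)phenyl]-3,7-dioxabicyclo[3.3.0]octan-8-one
Conditions: toluene, 100 °C
Reagents that add atoms: none
Why: Thermal decarboxylation of a malonic half-ester-type α-carboxy lactone proceeds through a cyclic transition state without base, and the lactone enol can be protonated at C1 only on the convex face because the bicycle must be cis-fused, which sets C1 as R.

Step 11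
Reactants: 16 the tris-silylated lactone
Product: 17 (1R,2S,5S,6S)-2-(3,4-dihydroxyphenyl)-6-(4-hydroxy-3,5-dimethoxyphenyl)-3,7-dioxabicyclo[3.3.0]octan-8-one (target)
Conditions: TBAF, AcOH (1:1.2), THF, 0 °C to rt
Reagents that add atoms: none
Why: Fluoride-mediated cleavage of aryl silyl ethers, with acetic acid protonating each phenoxide as it forms, so that neither quinone-methide ionisation at C6 nor enolate-driven ring opening at C2 should erode the endo,endo configuration.

**Compound list**

1 | 3,4-dihydroxybenzaldehyde | O=Cc1ccc(O)c(O)c1 | starting material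
2 | 3,4-bis(triisopropylsilyloxy)benzaldehyde | O=Cc1ccc(O[Si](C(C)C)(C(C)C)C(C)C)c(O[Si](C(C)C)(C(C)C)C(C)C)c1 | intermediate
3 | Meldrum's acid (2,2-dimethyl-1,3-dioxane-4,6-dione) | CC1(C)OC(=O)CC(=O)O1 | starting material
4 | 5-[3,4-bis(triisopropylsilyloxy)benzylidene]-2,2-dimethyl-1,3-dioxane-4,6-dione | CC1(C)OC(=O)C(=Cc2ccc(O[Si](C(C)C)(C(C)C)C(C)C)c(O[Si](C(C)C)(C(C)C)C(C)C)c2)C(=O)O1 | intermediate
5 | 2,6-dimethoxy-4-(4,4,5,5-tetramethyl-1,3,2-dioxaborolan-2-yl)phenol | COc1cc(B2OC(C)(C)C(C)(C)O2)cc(OC)c1O | starting material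
6 | [2,6-dimethoxy-4-(4,4,5,5-tetramethyl-1,3,2-dioxaborolan-2-yl)phenoxy]triisopropylsilane | COc1cc(B2OC(C)(C)C(C)(C)O2)cc(OC)c1O[Si](C(C)C)(C(C)C)C(C)C | intermediate
7 | 2-bromoprop-2-en-1-ol | C=C(Br)CO | starting material
8 | 2-[3,5-dimethoxy-4-(triisopropylsilyloxy)phenyl]prop-2-en-1-ol | C=C(CO)c1cc(OC)c(O[Si](C(C)C)(C(C)C)C(C)C)c(OC)c1 | intermediate
9 | 2-[3,5-dimethoxy-4-(triisopropylsilyloxy)phenyl]prop-2-enal | C=C(C=O)c1cc(OC)c(O[Si](C(C)C)(C(C)C)C(C)C)c(OC)c1 | intermediate
10 | rac-2-{1-[3,5-dimethoxy-4-(triisopropylsilyloxy)phenyl]vinyl}oxirane (racemate, no descriptor) | C=C(c1cc(OC)c(O[Si](C(C)C)(C(C)C)C(C)C)c(OC)c1)C1CO1 | intermediate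
11 | (1R,4S)-1-[3,4-bis(triisopropylsilyloxy)phenyl]-4-{1-[3,5-dimethoxy-4-(triisopropylsilyloxy)phenyl]vinyl}-8,8-dimethyl-2,7,9-trioxaspiro[4.5]decane-6,10-dione | CC1(C)OC(=O)C2(C(=O)O1)[C@@H](c1ccc(O[Si](C(C)C)(C(C)C)C(C)C)c(O[Si](C(C)C)(C(C)C)C(C)C)c1)OC[C@H]2C(=C)c1cc(OC)c(O[Si](C(C)C)(C(C)C)C(C)C)c(OC)c1 | intermediate
12 | ozonide of 11 (1,2,4-trioxolane on the former alkene, mixture at the trioxolane carbon) | CC1(C)OC(=O)C2(C(=O)O1)[C@@H](c1ccc(O[Si](C(C)C)(C(C)C)C(C)C)c(O[Si](C(C)C)(C(C)C)C(C)C)c1)OC[C@H]2C1(c2cc(OC)c(O[Si](C(C)C)(C(C)C)C(C)C)c(OC)c2)OOCO1 | intermediate (not isolated)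
13 | (1R,4S)-1-[3,4-bis(triisopropylsilyloxy)phenyl]-4-[3,5-dimethoxy-4-(triisopropylsilyloxy)benzoyl]-8,8-dimethyl-2,7,9-trioxaspiro[4.5]decane-6,10-dione | CC1(C)OC(=O)C2(C(=O)O1)[C@@H](c1ccc(O[Si](C(C)C)(C(C)C)C(C)C)c(O[Si](C(C)C)(C(C)C)C(C)C)c1)OC[C@H]2C(=O)c1cc(OC)c(O[Si](C(C)C)(C(C)C)C(C)C)c(OC)c1 | intermediate
14 | (1R,4S)-1-[3,4-bis(triisopropylsilyloxy)phenyl]-4-{(S)-hydroxy[3,5-dimethoxy-4-(triisopropylsilyloxy)phenyl]methyl}-8,8-dimethyl-2,7,9-trioxaspiro[4.5]decane-6,10-dione | CC1(C)OC(=O)C2(C(=O)O1)[C@@H](c1ccc(O[Si](C(C)C)(C(C)C)C(C)C)c(O[Si](C(C)C)(C(C)C)C(C)C)c1)OC[C@H]2[C@H](O)c1cc(OC)c(O[Si](C(C)C)(C(C)C)C(C)C)c(OC)c1 | intermediate (not isolated)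
15 | (1R,2R,5S,6S)-2-[3,4-bis(triisopropylsilyloxy)phenyl]-6-[3,5-dimethoxy-4-(triisopropylsilyloxy)phenyl]-8-oxo-3,7-dioxabicyclo[3.3.0]octane-1-carboxylic acid (CO2H on the convex face) | COc1cc([C@H]2OC(=O)[C@]3(C(=O)O)[C@H]2CO[C@@H]3c2ccc(O[Si](C(C)C)(C(C)C)C(C)C)c(O[Si](C(C)C)(C(C)C)C(C)C)c2)cc(OC)c1O[Si](C(C)C)(C(C)C)C(C)C | intermediate
16 | (1R,2S,5S,6S)-2-[3,4-bis(triisopropylsilyloxy)phenyl]-6-[3,5-dimethoxy-4-(triisopropylsilyloxy)phenyl]-3,7-dioxabicyclo[3.3.0]octan-8-one | COc1cc([C@H]2OC(=O)[C@@H]3[C@H]2CO[C@@H]3c2ccc(O[Si](C(C)C)(C(C)C)C(C)C)c(O[Si](C(C)C)(C(C)C)C(C)C)c2)cc(OC)c1O[Si](C(C)C)(C(C)C)C(C)C | intermediate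
17 | (1R,2S,5S,6S)-2-(3,4-dihydroxyphenyl)-6-(4-hydroxy-3,5-dimethoxyphenyl)-3,7-dioxabicyclo[3.3.0]octan-8-one | COc1cc([C@H]2OC(=O)[C@@H]3[C@H]2CO[C@@H]3c2ccc(O)c(O)c2)cc(OC)c1O | target

**Step count and risks**

Total steps: 11. Longest linear sequence: 9 steps (5 to 17, steps 3–11).

Steps most likely to fail:

1. Step 7. The 2-aryl substituent on the allyl unit may slow carbon–carbon closure at the hindered internal terminus, so that the dipole isomerises before it is captured. It may also lower the 2,4-cis or enantiofacial selectivity inside the chiral pocket. Fallback (sets out from 4, comes back at 14): the aryl group is taken off the allyl partner and C6 is arylated afterwards. Compound 4 and commercial racemic 2-vinyloxirane under the catalyst of step 7, its ligand enantiomer chosen for the (1R,4S) product, should give the 2,4-cis 4-vinyl spiro adduct F1. Ozonolysis through the ozonide F2 gives the aldehyde F3. Commercial 4-bromo-2,6-dimethoxyphenol is silylated to the aryl bromide F4 and converted with magnesium into the arylmagnesium bromide F5, which is added to F3 at −78 °C. With H and aryl exchanged at C6 relative to step 9, the Felkin–Anh model and a 1,3-chelate through O3 both predict the 6S configuration. This gives 14 as its magnesium alkoxide, which closes to 15 on warming; steps 8 and 9 are bypassed.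

2. Step 9. Reagent and substrate preferences oppose each other, and the bulky α-branched tetrahydrofuranyl group may not behave as the small substituent towards the oxazaborolidine, so facial selectivity may be poor. Fallback (sets out from 13, comes back at 16): the substrate bias is used and C6 is inverted later. Reduction with 2-methyl-CBS-oxazaborolidine and catecholborane, the catalyst enantiomer now matched with the Felkin–Anh preference, should give the (6R)-carbinol F6, which closes to the 6-epimeric lactone acid F7. Heating in toluene gives the exo-syringyl lactone F8. Lithium hydroxide in aqueous THF at 0 °C opens it to the hydroxy acid F9. Mitsunobu lactonisation (PPh3, DIAD, THF, 0 °C) lets the cis carboxylate displace the activated C6 hydroxyl with inversion, giving 16.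

3. Step 11. The endo,endo isomer is the less stable one; transient phenoxide or excess basic fluoride may ionise the benzylic C6–O7 bond through a quinone methide, or open the ring at C2 through the lactone enolate, and re-closure would epimerise to the exo series. Fallback (sets out from 15, comes back at 17): the last two operations are exchanged. Buffered fluoride on 15 gives the triphenol lactone acid F10 while C1 is still quaternary, so no lactone enolate can form and the carboxylic acid buffers the medium. Warming F10 in dioxane at about 90 °C then decarboxylates it to 17.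

**Further compounds**

F1 | step 7 | (1R,4S)-1-[3,4-bis(triisopropylsilyloxy)phenyl]-8,8-dimethyl-4-vinyl-2,7,9-trioxaspiro[4.5]decane-6,10-dione | CC1(C)OC(=O)C2(C(=O)O1)[C@@H](c1ccc(O[Si](C(C)C)(C(C)C)C(C)C)c(O[Si](C(C)C)(C(C)C)C(C)C)c1)OC[C@H]2C=C
F2 | step 7 | ozonide (1,2,4-trioxolane) of F1 | CC1(C)OC(=O)C2(C(=O)O1)[C@@H](c1ccc(O[Si](C(C)C)(C(C)C)C(C)C)c(O[Si](C(C)C)(C(C)C)C(C)C)c1)OC[C@H]2C1OOCO1
F3 | step 7 | (1R,4S)-1-[3,4-bis(triisopropylsilyloxy)phenyl]-8,8-dimethyl-6,10-dioxo-2,7,9-trioxaspiro[4.5]decane-4-carbaldehyde | CC1(C)OC(=O)C2(C(=O)O1)[C@@H](c1ccc(O[Si](C(C)C)(C(C)C)C(C)C)c(O[Si](C(C)C)(C(C)C)C(C)C)c1)OC[C@H]2C=O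
F4 | step 7 | (4-bromo-2,6-dimethoxyphenoxy)triisopropylsilane | COc1cc(Br)cc(OC)c1O[Si](C(C)C)(C(C)C)C(C)C
F5 | step 7 | [3,5-dimethoxy-4-(triisopropylsilyloxy)phenyl]magnesium bromide | COc1cc([Mg]Br)cc(OC)c1O[Si](C(C)C)(C(C)C)C(C)C
F6 | step 9 | (6R)-carbinol, C6 epimer of 14 | CC1(C)OC(=O)C2(C(=O)O1)[C@@H](c1ccc(O[Si](C(C)C)(C(C)C)C(C)C)c(O[Si](C(C)C)(C(C)C)C(C)C)c1)OC[C@H]2[C@@H](O)c1cc(OC)c(O[Si](C(C)C)(C(C)C)C(C)C)c(OC)c1
F7 | step 9 | C6 epimer of lactone acid 15 (syringyl exo) | COc1cc([C@@H]2OC(=O)[C@]3(C(=O)O)[C@H]2CO[C@@H]3c2ccc(O[Si](C(C)C)(C(C)C)C(C)C)c(O[Si](C(C)C)(C(C)C)C(C)C)c2)cc(OC)c1O[Si](C(C)C)(C(C)C)C(C)C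
F8 | step 9 | C6 epimer of lactone 16 (syringyl exo) | COc1cc([C@@H]2OC(=O)[C@@H]3[C@H]2CO[C@@H]3c2ccc(O[Si](C(C)C)(C(C)C)C(C)C)c(O[Si](C(C)C)(C(C)C)C(C)C)c2)cc(OC)c1O[Si](C(C)C)(C(C)C)C(C)C
F9 | step 9 | all-cis 2-[3,4-bis(triisopropylsilyloxy)phenyl]-4-{(R)-hydroxy[3,5-dimethoxy-4-(triisopropylsilyloxy)phenyl]methyl}tetrahydrofuran-3-carboxylic acid | COc1cc([C@H](O)[C@@H]2CO[C@H](c3ccc(O[Si](C(C)C)(C(C)C)C(C)C)c(O[Si](C(C)C)(C(C)C)C(C)C)c3)[C@@H]2C(=O)O)cc(OC)c1O[Si](C(C)C)(C(C)C)C(C)C
F10 | step 11 | (1R,2R,5S,6S)-2-(3,4-dihydroxyphenyl)-6-(4-hydroxy-3,5-dimethoxyphenyl)-8-oxo-3,7-dioxabicyclo[3.3.0]octane-1-carboxylic acid | COc1cc([C@H]2OC(=O)[C@]3(C(=O)O)[C@H]2CO[C@@H]3c2ccc(O)c(O)c2)cc(OC)c1O
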